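Throughout, "geranyl" means the (2E)-3,7-dimethylocta-2,6-dien-1-yl group. The benzofuran is numbered O1, C2, C3, C3a, C4 to C7, C7a; ring B atoms are primed and geranyl atoms double-primed. The six carbons of the open triketone chain are called chain C1 (bonded to C2 of the benzofuran) to chain C6 (the methyl terminus).

## Analysis of the target

The target is 5-(7-geranyl-6-hydroxybenzofuran-2-yl)benzene-1,3-diol: a benzofuran whose benzo ring (ring A) carries a hydroxyl on C6 and a geranyl chain on C7, and whose C2 carries ring B, a 3,5-dihydroxyphenyl group. It has no stereocenter; the only stereochemical element is the (E) geometry of the C2″=C3″ alkene, which is bought with the geranyl unit and only has to survive. The sensitive parts are the three free phenols (air oxidation, worst in base), the electron-rich C2=C3 bond of the furan, and above all the geranyl chain ortho to the C6 hydroxyl. Protic and Lewis acids add that hydroxyl to C2″=C3″ to give a chroman or start cation–olefin cyclisation, and hydrogenation or strong oxidants destroy the two trisubstituted alkenes. Two things make the synthesis hard: C7 lies in a contiguous 1,2,3-pattern between C7a (ring oxygen) and C6 (hydroxyl), where regiocontrol is weak, and every protecting group must come off without acid and without hydrogen. The plan rests on ring B: C1′ (bonded to C2), C3′ (OH) and C5′ (OH) alternate with three CH carbons. This is the pattern produced when a 1,3,5-triketone chain on C2 folds by aldol condensation between its methyl terminus and the ketone next to the heterocycle. Ring B can therefore be made last, in base, from a chain whose oxygens are already on the right carbons.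

## Retrosynthetic reasoning

**O6–allyl bond (14 from 13).** The last operation is removal of one allyl ether from 13 with zerovalent palladium and an amine, which involves neither acid nor hydrogen. O6 needs a group because the furan is built by alkylating the neighbouring phenol, and an allyl ether was chosen for two reasons. A silyl ether, which the base of the ring-forming step would remove in the same flask, is not reliable in the hot basic medium that closes the furan. A free phenoxide at C6 is conjugated through C3a–C3=C2 with the ketone that must accept the aldol, and would blunt it.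

**Ring B, bond C1′–C2′ (13 from 11).** Cutting the bond between the ipso carbon and one ortho carbon, and reading the two hydroxyls as carbonyls, unfolds ring B into the unbranched triketone 11. This is the only cut that needs no aryl–heteroaryl coupling and no pre-oxygenated arene. Forward, aqueous base must make chain C6 attack chain C1, and the adduct must lose water and enolise. The closure is 6-(enolendo)-exo-trig, because both enolate carbons (chain C5 and C6) end up inside the new ring. The reaction has to win over closure through an enol oxygen to a six-membered oxygen heterocycle, which is the reason for working in aqueous base and not in acid.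

**Chain C1–C2 bond (11 from 8 and 9).** The bond between the ketone carbon on C2 and the first methylene is cut, which gives the ester 8 and the terminal carbanion of the dianion 10, made from 9. The ester has no α-hydrogen, and the dianion reacts at its terminal carbon, so the chain is delivered in one step with all three oxygens in place.

**Furan ring, bonds O1–C2 and C2=C3 (8 from 4 and 5).** The furan is opened to the salicylaldehyde 4 and the two-carbon ester 5. Forward, O-alkylation gives 6, intramolecular aldol addition gives 7 and dehydration aromatises. The aldehyde carbon becomes C3 and the phenol oxygen becomes O1, so the 3-geranyl-4-oxygen pattern of the aldehyde maps onto C7 and C6 without ambiguity.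

**O4–allyl bond (4 from 3).** The two hydroxyls of 3 are told apart by the hydrogen bond between the 2-hydroxyl and the formyl group; the 4-hydroxyl is alkylated first.

**C3–C1″ bond (3 from 1 and 2).** The geranyl chain is attached at the carbon between the two hydroxyls of 1 by C-alkylation of the phenoxide with 2. This is the shortest access to the 1,2,3-pattern and uses two cheap materials; its price is moderate regiocontrol, accepted because it is the first step.

## Alternatives that were turned down

**Alternative 1:** Here the C2=C3 bond of the furan is cut. This leads back to an aryl ester with a formyl group ortho to the ester oxygen, 2-formyl-6-geranyl-5-(triisopropylsilyloxy)phenyl 3,5-bis(triisopropylsilyloxy)benzoate A2. A2 would be made from 3 by silylation of the 4-hydroxyl and aroylation of the 2-hydroxyl.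

In the forward direction, low-valent titanium made from TiCl3 and Zn would join the formyl carbon of A2 to its ester carbonyl carbon and strip both oxygens. The furan would close to 2-[3,5-bis(triisopropylsilyloxy)phenyl]-7-geranyl-6-(triisopropylsilyloxy)benzofuran A1, and fluoride would then free the three phenols of A1.

In its favour, ring B arrives intact in A2, so no aromatisation can fail. The plan is convergent and about as short as the chosen one. On the reliability of the ring construction it is probably the stronger plan.

Against it:
- It begins from the same aldehyde 3 and so gains nothing on the C7 problem.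
- The ortho-formyl aryl ester A2 is prone to acyl transfer.
- The coupling to A1 needs a large excess of titanium at reflux under slow addition, and intermolecular coupling of the aldehyde competes.
- Lewis-acidic TiCl3 and ZnCl2 meet the geranyl chain, which can start cation–olefin cyclisation.

In exchange, the chosen route offers a closure in plain aqueous base, no Lewis acid near the geranyl chain, one protecting group instead of three, and ring B from acetylacetone.

**Alternative 2:** Ring A is cut at C7–C7a, C5–C6 and C3a–C7a. The pieces are the diazo ketone (3E)-6-[3,5-bis(tert-butyldimethylsilyloxy)phenyl]-1-diazohex-3-en-5-yn-2-one A4 and the geranyl siloxyalkyne triisopropyl{[(4E)-5,9-dimethyldeca-4,8-dien-1-yn-1-yl]oxy}silane A5.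

In the forward direction, irradiation of A4 triggers a Wolff rearrangement to a vinylketene, which adds to A5. The cyclobutenone opens and recloses on warming (Danheiser benzannulation) to give 6-{[3,5-bis(tert-butyldimethylsilyloxy)phenyl]ethynyl}-2-geranyl-3-(triisopropylsilyloxy)phenol A3. Cyclisation of the phenol of A3 onto its alkyne and desilylation would finish the synthesis.

In its favour, the geranyl carbon is placed between the two oxygens by the alkyne A5 itself. On C7 regiocontrol this plan is clearly stronger than step 1 of the chosen route.

Against it:
- Both partners are multistep, sensitive compounds.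
- A5 is a skipped enyne that can isomerise to an allene.
- A4 is a conjugated diazo enynone whose photolysis competes with alkene isomerisation.
- The ketene can be intercepted by the geranyl alkenes.
- Two further steps follow the benzannulation before A3 becomes the target.

The chosen route is about half as long and needs no photochemistry and no diazo compound; what it gives up is the built-in regiocontrol at C7.

**Alternative 3:** Ring A is cut at C4=C5. The precursor is the furan (6E)-4-{5-[3,5-bis(tert-butyldimethylsilyloxy)phenyl]-3-vinylfuran-2-yl}-7,11-dimethyldodeca-1,6,10-trien-3-one A7, racemic at the carbon that bears the geranyl chain.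

In the forward direction, ring-closing metathesis of A7 with the second-generation Grubbs catalyst joins the vinyl group on the furan to the vinyl ketone terminus. The resulting dienone tautomerises at once to 2-[3,5-bis(tert-butyldimethylsilyloxy)phenyl]-7-geranylbenzofuran-6-ol A6.

In its favour, the geranyl position in A7 is fixed by enolate alkylation, again better than step 1 here. The C6 phenol of A6 appears unprotected.

Against it:
- A7 needs a 2,3,5-trisubstituted furan and a vinyl ketone prone to polymerisation, built over many steps.
- The catalyst can also engage the C2″=C3″ alkene.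
- Closing a cyclopentenone with the vinyl ketone would cut off most of the geranyl chain.
- Two silyl ethers of A6 still have to be removed.

The chosen route reaches its ring-forming substrate in four steps from bulk chemicals and exposes the geranyl chain to no metal carbene.

Key step: step 5

## Route

Remark on the chemistry: the triketone 11 and the related di- and triketones are drawn as keto tautomers; they will exist largely as hydrogen-bonded enols, which does not change the reasoning.

**Step 1**
Reactants: 1 2,4-dihydroxybenzaldehyde; 2 geranyl bromide
Product: 3 3-geranyl-2,4-dihydroxybenzaldehyde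
Conditions: KOH (aq, 10%), 1 in excess, 0 °C → rt
Reagents that add atoms: none
Why: Phenoxide C-alkylation in water: hydrogen bonding to the phenoxide oxygens disfavours O-alkylation, and C3, ortho to both oxygens, is the most electron-rich carbon, so SN2 displacement of bromide at the primary allylic carbon of 2 places the chain between the two hydroxyls and leaves the (E)-alkene unchanged; the reaction type is established for allylic halides and 2,4-dihydroxyaryl carbonyl compounds, with only moderate regiocontrol.

**Step 2**
Reactants: 3 3-geranyl-2,4-dihydroxybenzaldehyde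
Product: 4 4-(allyloxy)-3-geranyl-2-hydroxybenzaldehyde
Conditions: allyl bromide (1.05 equiv), K2CO3 (1.0 equiv), acetone, rt → 40 °C
Reagents that add atoms: allyl bromide, C=CCBr
Why: Williamson ether synthesis; the 2-hydroxyl is held in a hydrogen bond to the formyl oxygen and its phenoxide is the weaker nucleophile, so one equivalent of base and halide should alkylate the 4-hydroxyl selectively, as is usual for 2,4-dihydroxybenzaldehydes.

**Step 3**
Reactants: 4 4-(allyloxy)-3-geranyl-2-hydroxybenzaldehyde; 5 ethyl bromoacetate
Product: 8 ethyl 6-(allyloxy)-7-geranylbenzofuran-2-carboxylate, via aryloxyacetate ethyl [3-(allyloxy)-6-formyl-2-geranylphenoxy]acetate 6 (not isolated), via aldol ethyl 6-(allyloxy)-7-geranyl-3-hydroxy-2,3-dihydrobenzofuran-2-carboxylate 7 (not isolated)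
Conditions: 5 (1.2 equiv), K2CO3, DMF, 4 Å molecular sieves, 90 °C
Reagents that add atoms: none
Why: Rap–Stoermer-type benzofuran synthesis: O-alkylation of the remaining phenol gives 6, whose ester enolate adds to the ortho formyl group (5-exo-trig aldol) to give 7 as a mixture of diastereomers, and base-induced dehydration aromatises the furan and removes both new stereocenters; the allyl ether and the geranyl chain are inert to K2CO3 at this temperature, far below that of an aromatic Claisen rearrangement.

**Step 4**
Reactants: 9 acetylacetone (pentane-2,4-dione); 8 ethyl 6-(allyloxy)-7-geranylbenzofuran-2-carboxylate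
Product: 11 1-[6-(allyloxy)-7-geranylbenzofuran-2-yl]hexane-1,3,5-trione, via dilithioacetylacetone 10 (not isolated)
Conditions: 9 (3 equiv), LiN(iPr)2 (6 equiv), THF, 0 °C; then 8, 0 °C → rt; then AcOH (aq), 0 °C, to pH 6
Reagents that add atoms: LiN(iPr)2 (lithium diisopropylamide), [Li+].CC(C)[N-]C(C)C (its lithium is held in intermediate 10 only; none remains in 11)
Why: Claisen-type acylation of a 1,3-diketone dianion: the terminal carbanion of 10, its more basic and more nucleophilic carbon, attacks the ester, which has no α-hydrogen and cannot be enolised; the triketone is deprotonated by further 10 as it forms, which is why an excess is used and why no second acylation follows, and the mildly acidic quench avoids acid-induced closure to a 4-pyranone.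

**Step 5**
Reactants: 11 1-[6-(allyloxy)-7-geranylbenzofuran-2-yl]hexane-1,3,5-trione
Product: 13 5-[6-(allyloxy)-7-geranylbenzofuran-2-yl]benzene-1,3-diol, via aldol adduct 5-[6-(allyloxy)-7-geranylbenzofuran-2-yl]-5-hydroxycyclohexane-1,3-dione 12 (not isolated)
Conditions: KOH (aq, 2 M), EtOH, N2, high dilution, rt → 60 °C; then AcOH, 0 °C, to pH 6
Reagents that add atoms: none
Why: Hydroxide turns 11 into its enolates, and the small equilibrium share in which the terminal methyl ketone (chain C5/C6) is enolised while the chain C1 carbonyl is in its keto form adds C6 to C1 to give the aldol 12. The closest known reaction is the base-induced cyclisation of heptane-2,4,6-trione to orcinol, and aryl ketone termini are known acceptors in the related closures of 3,5,7-trioxo acids to 6-aryl-β-resorcylic acids. The ring closes in the 6-(enolendo)-exo-trig mode, since the enolate C5=C6 bond lies inside the new ring and the C1=O bond outside it, which the Baldwin rules for enolates favour. 12 then loses water by an E1cB elimination (deprotonation α to a ring carbonyl, loss of hydroxide from the carbinol carbon) and the cyclohexenedione enolises to the resorcinol 13, which makes the sequence irreversible. No stereocenter is formed, because the carbinol carbon of 12 carries two equivalent ring arms and becomes sp2. Of the possible carbon–carbon closures only C6 onto C1 gives a ring larger than four members; closure through oxygen to the 2-aryl-6-methyl-4-pyranone is kept out because such pyranones reopen to the triketone salt in aqueous hydroxide while the carbocycle is drained by aromatisation; intermolecular aldol reaction and retro-Claisen cleavage are held back by dilution and by the enolate form, which shields the carbonyls from hydroxide. The allyl ether keeps O6 from becoming a phenoxide, whose conjugation through C3a–C3=C2 would make the C1 carbonyl a vinylogous carboxylate and a poorer acceptor, and neither the allyl ether nor the geranyl chain reacts with aqueous KOH.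

**Step 6**
Reactants: 13 5-[6-(allyloxy)-7-geranylbenzofuran-2-yl]benzene-1,3-diol
Product: 14 5-(7-geranyl-6-hydroxybenzofuran-2-yl)benzene-1,3-diol (the target)
Conditions: Pd(PPh3)4 (5 mol %), morpholine (10 equiv), THF, degassed, rt
Reagents that add atoms: none
Why: Tsuji–Trost deallylation: zerovalent palladium ionises the aryl allyl ether to a π-allyl complex and the phenoxide, and morpholine traps the allyl group irreversibly and outcompetes the resorcinol carbons; the geranyl alkenes carry no leaving group and do not react, and no acid is present that could close the geranyl chain onto the freed hydroxyl.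

## Compound list

1 | 2,4-dihydroxybenzaldehyde | O=Cc1ccc(O)cc1O | starting material
2 | geranyl bromide, (2E)-1-bromo-3,7-dimethylocta-2,6-diene | CC(C)=CCC/C(C)=C/CBr | starting material
3 | 3-[(2E)-3,7-dimethylocta-2,6-dien-1-yl]-2,4-dihydroxybenzaldehyde | CC(C)=CCC/C(C)=C/Cc1c(O)ccc(C=O)c1O | intermediate
4 | 4-(allyloxy)-3-[(2E)-3,7-dimethylocta-2,6-dien-1-yl]-2-hydroxybenzaldehyde | CC(C)=CCC/C(C)=C/Cc1c(OCC=C)ccc(C=O)c1O | intermediate
5 | ethyl bromoacetate | CCOC(=O)CBr | starting material
6 | ethyl {3-(allyloxy)-2-[(2E)-3,7-dimethylocta-2,6-dien-1-yl]-6-formylphenoxy}acetate | CC(C)=CCC/C(C)=C/Cc1c(OCC=C)ccc(C=O)c1OCC(=O)OCC | intermediate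
7 | ethyl 6-(allyloxy)-7-[(2E)-3,7-dimethylocta-2,6-dien-1-yl]-3-hydroxy-2,3-dihydrobenzofuran-2-carboxylate (mixture of diastereomers, racemic) | CC(C)=CCC/C(C)=C/Cc1c(OCC=C)ccc2c1OC(C(=O)OCC)C2O | intermediate
8 | ethyl 6-(allyloxy)-7-[(2E)-3,7-dimethylocta-2,6-dien-1-yl]benzofuran-2-carboxylate | CC(C)=CCC/C(C)=C/Cc1c(OCC=C)ccc2cc(C(=O)OCC)oc12 | intermediate
9 | acetylacetone (pentane-2,4-dione) | CC(=O)CC(C)=O | starting material
10 | dilithioacetylacetone (dilithium salt of the pentane-2,4-dione dianion) | [Li+].[Li+].C=C([O-])C=C(C)[O-] | intermediate
11 | 1-{6-(allyloxy)-7-[(2E)-3,7-dimethylocta-2,6-dien-1-yl]benzofuran-2-yl}hexane-1,3,5-trione | CC(C)=CCC/C(C)=C/Cc1c(OCC=C)ccc2cc(C(=O)CC(=O)CC(C)=O)oc12 | intermediate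
12 | 5-{6-(allyloxy)-7-[(2E)-3,7-dimethylocta-2,6-dien-1-yl]benzofuran-2-yl}-5-hydroxycyclohexane-1,3-dione | CC(C)=CCC/C(C)=C/Cc1c(OCC=C)ccc2cc(C3(O)CC(=O)CC(=O)C3)oc12 | intermediate
13 | 5-{6-(allyloxy)-7-[(2E)-3,7-dimethylocta-2,6-dien-1-yl]benzofuran-2-yl}benzene-1,3-diol | CC(C)=CCC/C(C)=C/Cc1c(OCC=C)ccc2cc(-c3cc(O)cc(O)c3)oc12 | intermediate
14 | 5-{7-[(2E)-3,7-dimethylocta-2,6-dien-1-yl]-6-hydroxybenzofuran-2-yl}benzene-1,3-diol | CC(C)=CCC/C(C)=C/Cc1c(O)ccc2cc(-c3cc(O)cc(O)c3)oc12 | target

## Step count and least certain steps

Total step count: 6. Longest linear sequence: 6 steps (1 to 14); compounds 2, 5 and 9 enter as single building blocks.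

**Step 5 (key step).** The carbon–carbon bond formation may be too slow, because in aqueous base the chain C1 carbonyl is almost always part of a delocalised enolate and is further damped by the electron-rich benzofuran. Hydroxide may then cleave the chain by retro-Claisen fragmentation, or two molecules may condense with each other. The fallback sets out from 11 and comes back at 13. The trianion of 11 (LiN(iPr)2, THF) would be carboxylated with CO2 at the terminal methyl carbon to give 7-[6-(allyloxy)-7-geranylbenzofuran-2-yl]-3,5,7-trioxoheptanoic acid F1. In F1 the nucleophilic carbon is a methylene flanked by ketone and carboxyl, so it should close onto the aryl ketone in weakly basic aqueous buffer to give 6-[6-(allyloxy)-7-geranylbenzofuran-2-yl]-2,4-dihydroxybenzoic acid F2. F2 should then lose CO2 on warming in aqueous DMF to give 13.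

**Step 1.** Attack at C5, alkylation on oxygen and double alkylation compete with the wanted attack at C3, so conversion to 3 will be modest and a careful separation is needed. The fallback sets out from 2 and comes back at 3. 1,3-Bis(methoxymethoxy)benzene F3 would be lithiated between its two acetal oxygens (n-BuLi, THF, 0 °C) and alkylated with 2 in the presence of catalytic CuI to give 2-geranyl-1,3-bis(methoxymethoxy)benzene F4. A second directed lithiation ortho to one acetal (n-BuLi, TMEDA) and a quench with DMF would give 3-geranyl-2,4-bis(methoxymethoxy)benzaldehyde F5. Brief methanolysis of F5 with dilute HCl in MeOH at rt would return 3. Regiochemistry is then fixed by metalation, at the price of two more steps and one short exposure of the geranyl phenol to dilute acid, which must be stopped as soon as the acetals are gone.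

**Step 4.** Proton transfer from the triketone to the dianion may stall the acylation before the ester is consumed, and the acidified product may begin to close to the pyranone during purification. The fallback sets out from 4 and comes back at 11. Rap–Stoermer condensation of 4 with chloroacetone (K2CO3, DMF) would give 1-[6-(allyloxy)-7-geranylbenzofuran-2-yl]ethan-1-one F6. Claisen condensation of F6 with ethyl acetate (NaH, THF) would give 1-[6-(allyloxy)-7-geranylbenzofuran-2-yl]butane-1,3-dione F7. The dianion of F7 (LiN(iPr)2) would be acetylated at its terminal carbon with N-methoxy-N-methylacetamide. The tetrahedral adduct persists until work-up, so no acidic triketone is released in the flask to quench the dianion, and 11 is formed on acidification.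

**Step 6.** The π-allyl fragment may be recaptured by the electron-rich resorcinol ring instead of the amine, and the free triphenol may oxidise in air while palladium residues are removed. The fallback sets out from 8 and comes back at the target 14. The allyl group would be removed at the ester stage (Pd(PPh3)4, morpholine) to give ethyl 7-geranyl-6-hydroxybenzofuran-2-carboxylate F8, where no resorcinol competes. Silylation of F8 (iPr3SiCl, imidazole, DMF) would give ethyl 7-geranyl-6-(triisopropylsilyloxy)benzofuran-2-carboxylate F9. Acylation of 10 with F9 as in step 4 would give 1-[7-geranyl-6-(triisopropylsilyloxy)benzofuran-2-yl]hexane-1,3,5-trione F10. Aqueous KOH would cleave the aryl silyl ether of F10 in the flask to 1-(7-geranyl-6-hydroxybenzofuran-2-yl)hexane-1,3,5-trione F11 and cyclise it, so that acidification gives 14 with no deprotection after the ring closure. The price is a less electrophilic acceptor carbonyl during the closure.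

## Further compounds

F1 | step 5 | 7-{6-(allyloxy)-7-[(2E)-3,7-dimethylocta-2,6-dien-1-yl]benzofuran-2-yl}-3,5,7-trioxoheptanoic acid | CC(C)=CCC/C(C)=C/Cc1c(OCC=C)ccc2cc(C(=O)CC(=O)CC(=O)CC(=O)O)oc12
F2 | step 5 | 6-{6-(allyloxy)-7-[(2E)-3,7-dimethylocta-2,6-dien-1-yl]benzofuran-2-yl}-2,4-dihydroxybenzoic acid | CC(C)=CCC/C(C)=C/Cc1c(OCC=C)ccc2cc(-c3cc(O)cc(O)c3C(=O)O)oc12
F3 | step 1 | 1,3-bis(methoxymethoxy)benzene | COCOc1cccc(OCOC)c1
F4 | step 1 | 2-[(2E)-3,7-dimethylocta-2,6-dien-1-yl]-1,3-bis(methoxymethoxy)benzene | CC(C)=CCC/C(C)=C/Cc1c(OCOC)cccc1OCOC
F5 | step 1 | 3-[(2E)-3,7-dimethylocta-2,6-dien-1-yl]-2,4-bis(methoxymethoxy)benzaldehyde | CC(C)=CCC/C(C)=C/Cc1c(OCOC)ccc(C=O)c1OCOC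
F6 | step 4 | 1-{6-(allyloxy)-7-[(2E)-3,7-dimethylocta-2,6-dien-1-yl]benzofuran-2-yl}ethan-1-one | CC(C)=CCC/C(C)=C/Cc1c(OCC=C)ccc2cc(C(C)=O)oc12
F7 | step 4 | 1-{6-(allyloxy)-7-[(2E)-3,7-dimethylocta-2,6-dien-1-yl]benzofuran-2-yl}butane-1,3-dione | CC(C)=CCC/C(C)=C/Cc1c(OCC=C)ccc2cc(C(=O)CC(C)=O)oc12
F8 | step 6 | ethyl 7-[(2E)-3,7-dimethylocta-2,6-dien-1-yl]-6-hydroxybenzofuran-2-carboxylate | CC(C)=CCC/C(C)=C/Cc1c(O)ccc2cc(C(=O)OCC)oc12
F9 | step 6 | ethyl 7-[(2E)-3,7-dimethylocta-2,6-dien-1-yl]-6-(triisopropylsilyloxy)benzofuran-2-carboxylate | CC(C)=CCC/C(C)=C/Cc1c(O[Si](C(C)C)(C(C)C)C(C)C)ccc2cc(C(=O)OCC)oc12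
F10 | step 6 | 1-{7-[(2E)-3,7-dimethylocta-2,6-dien-1-yl]-6-(triisopropylsilyloxy)benzofuran-2-yl}hexane-1,3,5-trione | CC(C)=CCC/C(C)=C/Cc1c(O[Si](C(C)C)(C(C)C)C(C)C)ccc2cc(C(=O)CC(=O)CC(C)=O)oc12
F11 | step 6 | 1-{7-[(2E)-3,7-dimethylocta-2,6-dien-1-yl]-6-hydroxybenzofuran-2-yl}hexane-1,3,5-trione | CC(C)=CCC/C(C)=C/Cc1c(O)ccc2cc(C(=O)CC(=O)CC(C)=O)oc12
A1 | alternative 1 | 2-[3,5-bis(triisopropylsilyloxy)phenyl]-7-[(2E)-3,7-dimethylocta-2,6-dien-1-yl]-6-(triisopropylsilyloxy)benzofuran | CC(C)=CCC/C(C)=C/Cc1c(O[Si](C(C)C)(C(C)C)C(C)C)ccc2cc(-c3cc(O[Si](C(C)C)(C(C)C)C(C)C)cc(O[Si](C(C)C)(C(C)C)C(C)C)c3)oc12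
A2 | alternative 1 | 2-formyl-6-[(2E)-3,7-dimethylocta-2,6-dien-1-yl]-5-(triisopropylsilyloxy)phenyl 3,5-bis(triisopropylsilyloxy)benzoate | CC(C)=CCC/C(C)=C/Cc1c(O[Si](C(C)C)(C(C)C)C(C)C)ccc(C=O)c1OC(=O)c1cc(O[Si](C(C)C)(C(C)C)C(C)C)cc(O[Si](C(C)C)(C(C)C)C(C)C)c1
A3 | alternative 2 | 6-{[3,5-bis(tert-butyldimethylsilyloxy)phenyl]ethynyl}-2-[(2E)-3,7-dimethylocta-2,6-dien-1-yl]-3-(triisopropylsilyloxy)phenol | CC(C)=CCC/C(C)=C/Cc1c(O[Si](C(C)C)(C(C)C)C(C)C)ccc(C#Cc2cc(O[Si](C)(C)C(C)(C)C)cc(O[Si](C)(C)C(C)(C)C)c2)c1O
A4 | alternative 2 | (3E)-6-[3,5-bis(tert-butyldimethylsilyloxy)phenyl]-1-diazohex-3-en-5-yn-2-one | [N-]=[N+]=CC(=O)/C=C/C#Cc1cc(O[Si](C)(C)C(C)(C)C)cc(O[Si](C)(C)C(C)(C)C)c1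
A5 | alternative 2 | triisopropyl{[(4E)-5,9-dimethyldeca-4,8-dien-1-yn-1-yl]oxy}silane | CC(C)=CCC/C(C)=C/CC#CO[Si](C(C)C)(C(C)C)C(C)C
A6 | alternative 3 | 2-[3,5-bis(tert-butyldimethylsilyloxy)phenyl]-7-[(2E)-3,7-dimethylocta-2,6-dien-1-yl]benzofuran-6-ol | CC(C)=CCC/C(C)=C/Cc1c(O)ccc2cc(-c3cc(O[Si](C)(C)C(C)(C)C)cc(O[Si](C)(C)C(C)(C)C)c3)oc12
A7 | alternative 3 | (6E)-4-{5-[3,5-bis(tert-butyldimethylsilyloxy)phenyl]-3-vinylfuran-2-yl}-7,11-dimethyldodeca-1,6,10-trien-3-one (racemic at C4) | C=CC(=O)C(C/C=C(\C)CCC=C(C)C)c1oc(-c2cc(O[Si](C)(C)C(C)(C)C)cc(O[Si](C)(C)C(C)(C)C)c2)cc1C=C
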